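**Plan**

- Retrosynthesis first removes the C3 hydroxyl and masks the 2'- and 5-hydroxyls as benzyl and methyl ethers, which leads back to 2'-benzyloxy-5,7,8,4'-tetramethoxyflavone.
- Ring C is then cut at C4a–C4, C4–C3 and O1–C2. The C4 carbonyl lies between aryl carbon C4a and C3, and O1 sits on the neighbouring ring-A carbon C8a, so the pyranone is the sum of an ortho-iodophenol, CO and a terminal arylalkyne.
- Forward, ring A is prepared as 2-iodo-3,5,6-trimethoxyphenol from 3-hydroxy-4,5-dimethoxybenzaldehyde: carbamate formation, Baeyer–Villiger oxidation, methylation, carbamate-directed ortho-iodination, hydrolysis.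
- Ring B is prepared as 2-(benzyloxy)-1-ethynyl-4-methoxybenzene from 2-hydroxy-4-methoxybenzaldehyde: benzylation, Ohira–Bestmann homologation.
- The palladium-catalysed three-component carbonylative annulation closes ring C, the only ring made in the route. Dioxirane epoxidation with acid opening then installs the 3-OH, and BCl3 frees the 2'- and 5-hydroxyls.
- The target has no stereocentre. The only stereogenic intermediate, the racemic 2,3-epoxide, loses both centres on ring opening.

Key step: step 8

Remark: 3-hydroxy-4,5-dimethoxybenzaldehyde, 2-hydroxy-4-methoxybenzaldehyde, carbon monoxide and dimethyl (1-diazo-2-oxopropyl)phosphonate are assumed to be commercially available.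

**Route**

Step 1
Reactants: 1 3-hydroxy-4,5-dimethoxybenzaldehyde
Product: 2 5-formyl-2,3-dimethoxyphenyl N,N-diethylcarbamate
Conditions: Et2NCOCl, K2CO3, MeCN, reflux
Reagents that add atoms: N,N-diethylcarbamoyl chloride, CCN(CC)C(Cl)=O
Why: O-carbamoylation of the phenoxide (nucleophilic acyl substitution) should install a group that withstands peracid and mild base and later serves as the directing group for metalation.

Step 2
Reactants: 2 5-formyl-2,3-dimethoxyphenyl N,N-diethylcarbamate
Product: 4 5-hydroxy-2,3-dimethoxyphenyl N,N-diethylcarbamate, via aryl formate 3 (not isolated)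
Conditions: mCPBA, CH2Cl2, 0 °C to rt; then K2CO3 (cat.), MeOH, rt
Reagents that add atoms: 3-chloroperoxybenzoic acid, O=C(OO)c1cccc(Cl)c1
Why: In this Baeyer–Villiger (Dakin-type) oxidation the electron-rich aryl group with its para methoxy group should migrate in the Criegee intermediate, and the resulting formate is methanolysed under conditions that leave the diethylcarbamate intact.

Step 3
Reactants: 4 5-hydroxy-2,3-dimethoxyphenyl N,N-diethylcarbamate
Product: 5 2,3,5-trimethoxyphenyl N,N-diethylcarbamate
Conditions: MeI, K2CO3, acetone, reflux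
Reagents that add atoms: iodomethane, CI
Why: Williamson etherification of the only free phenol should complete the 2,3,5-trimethoxy pattern without touching the carbamate.

Step 4
Reactants: 5 2,3,5-trimethoxyphenyl N,N-diethylcarbamate
Product: 7 2-iodo-3,5,6-trimethoxyphenyl N,N-diethylcarbamate, via ortho-lithiated carbamate 6 (not isolated)
Conditions: s-BuLi, TMEDA, THF, −78 °C; then I2, THF, −78 °C to rt
Reagents that add atoms: iodine, II
Why: In this directed ortho-metalation the hydrogen between the carbamate, the strongest directing group present, and the adjacent methoxy group should be removed selectively, and iodine quench at −78 °C should forestall the anionic ortho-Fries shift.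

Step 5
Reactants: 7 2-iodo-3,5,6-trimethoxyphenyl N,N-diethylcarbamate
Product: 8 2-iodo-3,5,6-trimethoxyphenol
Conditions: NaOH, EtOH/H2O, reflux; acidic work-up
Reagents that add atoms: none
Why: Basic hydrolysis of the aryl carbamate should release the phenol that becomes O1, since the aryl iodide and the methyl ethers are inert to hydroxide.

Step 6
Reactants: 9 2-hydroxy-4-methoxybenzaldehyde
Product: 10 2-(benzyloxy)-4-methoxybenzaldehyde
Conditions: BnBr, K2CO3, DMF, 60 °C
Reagents that add atoms: benzyl bromide, BrCc1ccccc1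
Why: Williamson etherification in DMF should alkylate the hydrogen-bonded ortho hydroxyl cleanly and mask the future 2'-OH as a benzyl ether that survives amines, palladium, CO and dioxirane.

Step 7
Reactants: 10 2-(benzyloxy)-4-methoxybenzaldehyde
Product: 11 2-(benzyloxy)-1-ethynyl-4-methoxybenzene
Conditions: MeC(O)C(N2)P(O)(OMe)2, K2CO3, MeOH, rt
Reagents that add atoms: dimethyl (1-diazo-2-oxopropyl)phosphonate, CC(=O)C(=[N+]=[N-])P(=O)(OC)OC
Why: The Ohira–Bestmann variant of the Seyferth–Gilbert homologation should turn the aryl aldehyde into the terminal alkyne in one operation under mild carbonate conditions that the benzyl ether tolerates.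

Step 8
Reactants: 8 2-iodo-3,5,6-trimethoxyphenol; 11 2-(benzyloxy)-1-ethynyl-4-methoxybenzene; 12 carbon monoxide
Product: 15 2-[2-(benzyloxy)-4-methoxyphenyl]-5,7,8-trimethoxy-4H-chromen-4-one, via ynone 13 (not isolated), via enaminone 14 (not isolated)
Conditions: PdCl2(dppf) (5 mol %), CO (20 bar), Et2NH, 120 °C
Reagents that add atoms: carbon monoxide (compound 12), [C-]#[O+]
Why: Zerovalent palladium, formed in situ from PdCl2(dppf), inserts into the C–I bond of 8, CO inserts to give an aroylpalladium iodide, and amine-assisted coupling with the terminal alkyne 11 followed by reductive elimination forges C4a–C4 and C4–C3 as ynone 13. Diethylamine then adds to the ynone to give β-aminoenone 14, and the ortho phenol oxygen attacks the β-carbon and expels the amine, forming O1–C2. The closest known reaction type is the palladium-catalysed carbonylative annulation (carbonylative Sonogashira coupling–cyclisation) of ortho-iodophenols and terminal arylacetylenes to flavones in a secondary amine. Ring C closes in a 6-endo mode, 6-endo-trig addition–elimination on the enaminone and formally 6-endo-dig on the ynone. No stereocentre is created. The step needs CO insertion ahead of alkyne coupling and six- rather than five-membered closure: the electron-rich arylpalladium flanked by OH and OMe and the 20 bar of CO favour acyl formation over direct coupling to a benzofuran, and the amine addition–elimination path steers the ynone to the flavone instead of the aurone.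

Step 9
Reactants: 15 2-[2-(benzyloxy)-4-methoxyphenyl]-5,7,8-trimethoxy-4H-chromen-4-one
Product: 17 2-[2-(benzyloxy)-4-methoxyphenyl]-3-hydroxy-5,7,8-trimethoxy-4H-chromen-4-one, via flavone 2,3-epoxide 16 (not isolated)
Conditions: DMDO, acetone/CH2Cl2, 0 °C to rt; then p-TsOH (cat.), CH2Cl2, rt
Reagents that add atoms: dimethyldioxirane, CC1(C)OO1
Why: Dioxirane epoxidation of the C2=C3 enol-ether double bond gives the racemic epoxide, whose acid-catalysed opening at C2 to an O1-stabilised cation and loss of H3 should deliver the flavonol, erasing both transient stereocentres.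

Step 10
Reactants: 17 2-[2-(benzyloxy)-4-methoxyphenyl]-3-hydroxy-5,7,8-trimethoxy-4H-chromen-4-one
Product: 18 3,5-dihydroxy-2-(2-hydroxy-4-methoxyphenyl)-7,8-dimethoxy-4H-chromen-4-one (3,5,2'-trihydroxy-7,8,4'-trimethoxyflavone)
Conditions: BCl3, C6HMe5, CH2Cl2, −78 °C to rt; then MeOH/H2O
Reagents that add atoms: none
Why: In this Lewis-acid ether cleavage BCl3 should remove the aryl benzyl ether (the benzyl cation being trapped by pentamethylbenzene) and, through chelation to the C4 carbonyl, only the peri 5-O-methyl group, leaving the unchelated 7-, 8- and 4'-methyl ethers in place.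

**Compound list**

1 | 3-hydroxy-4,5-dimethoxybenzaldehyde | COc1cc(C=O)cc(O)c1OC | starting material
2 | 5-formyl-2,3-dimethoxyphenyl N,N-diethylcarbamate | CCN(CC)C(=O)Oc1cc(C=O)cc(OC)c1OC | intermediate
3 | 3-[(diethylcarbamoyl)oxy]-4,5-dimethoxyphenyl formate | CCN(CC)C(=O)Oc1cc(OC=O)cc(OC)c1OC | intermediate (not isolated)
4 | 5-hydroxy-2,3-dimethoxyphenyl N,N-diethylcarbamate | CCN(CC)C(=O)Oc1cc(O)cc(OC)c1OC | intermediate
5 | 2,3,5-trimethoxyphenyl N,N-diethylcarbamate | CCN(CC)C(=O)Oc1cc(OC)cc(OC)c1OC | intermediate
6 | {2-[(diethylcarbamoyl)oxy]-3,4,6-trimethoxyphenyl}lithium | [Li]c1c(OC)cc(OC)c(OC)c1OC(=O)N(CC)CC | intermediate (not isolated)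
7 | 2-iodo-3,5,6-trimethoxyphenyl N,N-diethylcarbamate | CCN(CC)C(=O)Oc1c(I)c(OC)cc(OC)c1OC | intermediate
8 | 2-iodo-3,5,6-trimethoxyphenol | COc1cc(OC)c(OC)c(O)c1I | intermediate
9 | 2-hydroxy-4-methoxybenzaldehyde | COc1ccc(C=O)c(O)c1 | starting material
10 | 2-(benzyloxy)-4-methoxybenzaldehyde | COc1ccc(C=O)c(OCc2ccccc2)c1 | intermediate
11 | 2-(benzyloxy)-1-ethynyl-4-methoxybenzene | C#Cc1ccc(OC)cc1OCc1ccccc1 | intermediate
12 | carbon monoxide | [C-]#[O+] | starting material
13 | 3-[2-(benzyloxy)-4-methoxyphenyl]-1-(2-hydroxy-3,4,6-trimethoxyphenyl)prop-2-yn-1-one | COc1ccc(C#CC(=O)c2c(OC)cc(OC)c(OC)c2O)c(OCc2ccccc2)c1 | intermediate (not isolated)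
14 | (E)-3-[2-(benzyloxy)-4-methoxyphenyl]-3-(diethylamino)-1-(2-hydroxy-3,4,6-trimethoxyphenyl)prop-2-en-1-one (E geometry expected; either geometry can cyclise) | CCN(CC)/C(=C/C(=O)c1c(OC)cc(OC)c(OC)c1O)c1ccc(OC)cc1OCc1ccccc1 | intermediate (not isolated)
15 | 2-[2-(benzyloxy)-4-methoxyphenyl]-5,7,8-trimethoxy-4H-chromen-4-one | COc1ccc(-c2cc(=O)c3c(OC)cc(OC)c(OC)c3o2)c(OCc2ccccc2)c1 | intermediate
16 | 2-[2-(benzyloxy)-4-methoxyphenyl]-2,3-epoxy-5,7,8-trimethoxy-2,3-dihydro-4H-chromen-4-one (racemic, cis-fused; one enantiomer drawn) | COc1ccc([C@]23Oc4c(OC)c(OC)cc(OC)c4C(=O)[C@H]2O3)c(OCc2ccccc2)c1 | intermediate (not isolated)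
17 | 2-[2-(benzyloxy)-4-methoxyphenyl]-3-hydroxy-5,7,8-trimethoxy-4H-chromen-4-one | COc1ccc(-c2oc3c(OC)c(OC)cc(OC)c3c(=O)c2O)c(OCc2ccccc2)c1 | intermediate
18 | 3,5-dihydroxy-2-(2-hydroxy-4-methoxyphenyl)-7,8-dimethoxy-4H-chromen-4-one | COc1ccc(-c2oc3c(OC)c(OC)cc(O)c3c(=O)c2O)c(O)c1 | target

**Step count**

Total: 10 steps. Longest linear sequence: 8 steps (steps 1–5, 8, 9, 10 from compound 1); the alkyne branch adds 2 steps (6, 7).

**Steps most likely to fail**

Step 8. The arylpalladium species may couple with the alkyne before CO insertion, the aroylpalladium may be captured by diethylamine, or oxidative addition into the hindered, electron-rich C–I bond may be slow. The fallback builds the ynone without palladium or CO; it sets out from iodophenol 8 and alkyne 11 and returns to the route at ynone 13, which is closed to flavone 15. Iodophenol 8 would be protected with MOMCl and i-Pr2NEt in CH2Cl2 as 2-iodo-1,4,5-trimethoxy-3-(methoxymethoxy)benzene F1. Alkyne 11 would be deprotonated with n-BuLi in THF at −78 °C to lithium [2-(benzyloxy)-4-methoxyphenyl]acetylide F2, and acylation with N-methoxy-N-methylcarbamoyl chloride would give 3-[2-(benzyloxy)-4-methoxyphenyl]-N-methoxy-N-methylprop-2-ynamide F3. Iodine–lithium exchange on F1 with n-BuLi in THF at −78 °C would give [3,4,6-trimethoxy-2-(methoxymethoxy)phenyl]lithium F4. Its addition to F3 and a cold aqueous NH4Cl quench should furnish 3-[2-(benzyloxy)-4-methoxyphenyl]-1-[3,4,6-trimethoxy-2-(methoxymethoxy)phenyl]prop-2-yn-1-one F5. HCl in MeOH would then remove the methoxymethyl group to give ynone 13, and Et2NH in EtOH should close it through enaminone 14 to flavone 15.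

Step 9. Epoxidation of the twisted, electron-poor C2=C3 bond may be slow, so that oxidation at the benzylic CH2 of the benzyl ether or on the electron-rich rings competes. The fallback replaces the electrophilic oxidant by C3 metalation; it sets out from flavone 15 and returns at flavonol 17. Deprotonation of 15 at C3 with LiN(i-Pr)2 in THF at −78 °C would give {2-[2-(benzyloxy)-4-methoxyphenyl]-5,7,8-trimethoxy-4-oxo-4H-chromen-3-yl}lithium F6. Trapping with B(OMe)3 would give lithium {2-[2-(benzyloxy)-4-methoxyphenyl]-5,7,8-trimethoxy-4-oxo-4H-chromen-3-yl}trimethoxyborate F7, and oxidation of the C–B bond with H2O2 in AcOH should give 17.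

Step 10. Ether cleavage may be unselective, with loss of the 8-, 7- or 4'-methyl group alongside the 5-methyl group, or the liberated benzyl cation may alkylate an electron-rich ring. The fallback separates the two deprotections; it sets out from flavonol 17 and returns at target 18. Hydrogenolysis of 17 with H2 and Pd/C in EtOAc/MeOH would remove the benzyl group as toluene and give 3-hydroxy-2-(2-hydroxy-4-methoxyphenyl)-5,7,8-trimethoxy-4H-chromen-4-one F8. Chelation-controlled demethylation of the 5-methoxy group with AlCl3 in MeCN at 60 °C should then give 18.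

**Further compounds**

F1 | step 8 | 2-iodo-1,4,5-trimethoxy-3-(methoxymethoxy)benzene | COCOc1c(I)c(OC)cc(OC)c1OC
F2 | step 8 | lithium [2-(benzyloxy)-4-methoxyphenyl]acetylide | [Li]C#Cc1ccc(OC)cc1OCc1ccccc1
F3 | step 8 | 3-[2-(benzyloxy)-4-methoxyphenyl]-N-methoxy-N-methylprop-2-ynamide | CON(C)C(=O)C#Cc1ccc(OC)cc1OCc1ccccc1
F4 | step 8 | [3,4,6-trimethoxy-2-(methoxymethoxy)phenyl]lithium | [Li]c1c(OC)cc(OC)c(OC)c1OCOC
F5 | step 8 | 3-[2-(benzyloxy)-4-methoxyphenyl]-1-[3,4,6-trimethoxy-2-(methoxymethoxy)phenyl]prop-2-yn-1-one | COCOc1c(C(=O)C#Cc2ccc(OC)cc2OCc2ccccc2)c(OC)cc(OC)c1OC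
F6 | step 9 | {2-[2-(benzyloxy)-4-methoxyphenyl]-5,7,8-trimethoxy-4-oxo-4H-chromen-3-yl}lithium | COc1ccc(-c2oc3c(OC)c(OC)cc(OC)c3c(=O)c2[Li])c(OCc2ccccc2)c1
F7 | step 9 | lithium {2-[2-(benzyloxy)-4-methoxyphenyl]-5,7,8-trimethoxy-4-oxo-4H-chromen-3-yl}trimethoxyborate | [Li+].CO[B-](OC)(OC)c1c(-c2ccc(OC)cc2OCc2ccccc2)oc2c(OC)c(OC)cc(OC)c2c1=O
F8 | step 10 | 3-hydroxy-2-(2-hydroxy-4-methoxyphenyl)-5,7,8-trimethoxy-4H-chromen-4-one | COc1ccc(-c2oc3c(OC)c(OC)cc(OC)c3c(=O)c2O)c(O)c1
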